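(The data stem from a simulated flask for an exercise.)

We start from a leftover: E reads no more than 2.7 % from 5.00 h on in the south-west run and no more than 1.6 % from 6.00 h on in the south-east run, yet Q levels off short of the E charged. Averaged from 5.00 h, the south-west plateau is 83.2 %, which leaves 16.8 % of the E charged elsewhere. Averaged from 6.00 h, the south-east plateau is 77.8 %, which leaves 22.2 %.

| setting | south-west | south-east | flask |
|---|---|---|---|
| E | 0.16 M | 0.16 M | 0.16 M |
| D | 0.64 M | 0.64 M | 0.640 M |
| Z | 0.040 M | 0.16 M | 0.0800 M |
| remark | run made earlier | run made earlier |  |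
| time |  |  | 25 h |
| volume of the second phase over the first |  |  | 0.25 |

| run | time / h | Q / % | E / % |
|---|---|---|---|
| south-west | 5.00 | 83.4 | 2.2 |
| south-west | 10.0 | 83.1 | 0 |
| south-west | 15.0 | 84.2 | 0.2 |
| south-west | 20.0 | 81.9 | 1.4 |
| south-west | 25.0 | 82.9 | 2.7 |
| south-west | 30.0 | 84.0 | 0.6 |
| south-east | 2.00 | 69.3 | 13.8 |
| south-east | 6.00 | 77.6 | 0 |
| south-east | 10.0 | 79.1 | 0 |
| south-east | 15.0 | 77.4 | 1.6 |
| south-east | 25.0 | 77.4 | 0.2 |
| south-east | 30.0 | 77.7 | 0.6 |

(each reading ± 1 percentage point)

- in the second phase: D; everything else is in the first
- charges count per volume of the first phase; a concentration in a rate is the amount of a species over the volume of its own phase; every rate counts per litre of the first phase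
- the numbers in the tables scatter with a standard deviation of 1 percentage point
- the earlier runs hold the two phases in the same ratio of volumes as the flask asked about

- how much Q there is at 25 h, in percent of the E charged
- part of the E charged that has reacted at 25 h

Z in the flask is more than in the south-west run and less than in the south-east run, so we take the two plateaus as our first estimate of the upper and lower bounds on Q. To tighten them, we define the Z price s as the part of the E charged that is lost per mole per litre of Z, read from the two plateaus: s = 0.451 M⁻¹. If the leftover grows in proportion to Z, the flask pays a Z tax, s times its Z, of 3.61 %. Added to the part of the leftover that does not depend on Z, this puts Q at 81.4 %, our upper end. If the leftover grows with the logarithm of Z instead, the flask sits at the geometric middle of the two Z charges and takes the mean of the plateaus, 80.5 %, our lower end.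

The forecast gave 81.2 % of Q, from 79.8 % to 82.5 %, and that central value is more than our lower end and less than our upper end. It gave 99.9 % of E reacted, and held that “the plateau is simply the selectivity”.

The flask gives 81.5 % of Q, close to our upper end, with 100 % of E reacted.

    G ⇌ D, rate k1*([G] - [D]/K1) per volume of the first phase (partition coefficient = 0.950, kL = 2.92 h⁻¹)
    E + G → Q (k = 2.02 M⁻¹ h⁻¹)
    E + Q → X (k = 0.335 M⁻¹ h⁻¹)
    E + Z → J (k = 0.472 M⁻¹ h⁻¹)
    Q ⇌ L (K = 0.118, k = 0.101 h⁻¹)

The Z tax of 3.61 % stands beside 3.94 % of J in the flask at 25.0 h. The neighbour flask, charged with 0.40 M of E, keeps Z at 0.0800 M, so the same reckoning again gives 3.61 %. Its J stands at 4.35 %, within a leftover of 27.6 %. Its Q is 72.4 %, and its X is 14.7 % against 4.99 % in the flask.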